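**Target:** (2R,3R)-2-(4-hydroxy-3,5-dimethoxyphenyl)-7-methoxy-3-methyl-5-[(E)-prop-1-enyl]-2,3-dihydrobenzofuran (2,3-trans), compound 21.

**Retrosynthetic overview**
1. Target ⇒ desilylation ⇒ Suzuki–Miyaura propenylation of a 5-bromo-2,3-dihydrobenzofuran (C5–propenyl bond).
2. Key disconnection: C3–C3a and C2–O1 are cut together, an enantioselective palladium-catalysed Heck–Matsuda oxyarylation joining a ring A aminophenol (as its diazonium salt) and an (E)-arylpropene.
3. Ring A fragment: anisole ⇒ ortho-hydroxylation, para-bromination, ortho-nitration, reduction.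
4. Arylpropene fragment: resorcinol ⇒ methylation, ortho-hydroxylation, silylation, iridium C–H borylation and Suzuki coupling with (E)-1-bromopropene.
5. Ring order: both benzene rings are bought; the dihydrofuran ring is the only ring made, in the key step.

Assumption: the (S)-ligand in step 9 is taken to give the (2R,3R) series; if it gives the mirror image, the (R)-ligand is used with no other change.

**Route**

Step 1
Reactants: 1 anisole
Product: 4 2-methoxyphenol, via 2-methoxyphenyllithium 2 (not isolated), via lithium trimethoxy(2-methoxyphenyl)borate 3 (not isolated)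
Conditions: n-BuLi, TMEDA, Et2O, 0 °C → rt; B(OMe)3, −78 °C → rt; 30% H2O2, AcOH, 0 °C → rt
Reagents that add atoms: hydrogen peroxide (OO)
Why: Directed ortho-metalation by the methoxy group, borylation and oxidative C–B to C–O migration place the hydroxyl ortho to OMe; no stereocenter.

Step 2
Reactants: 4 2-methoxyphenol
Product: 5 4-bromo-2-methoxyphenol
Conditions: NBS (1.0 equiv), MeCN, 0 °C → rt
Reagents that add atoms: N-bromosuccinimide (O=C1CCC(=O)N1Br)
Why: Electrophilic aromatic bromination in which the free hydroxyl, the strongest director, sends bromine to its open para position.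

Step 3
Reactants: 5 4-bromo-2-methoxyphenol
Product: 6 4-bromo-2-methoxy-6-nitrophenol
Conditions: 65% HNO3 (1.05 equiv), AcOH, 5–10 °C
Reagents that add atoms: nitric acid (O[N+](=O)[O-])
Why: Electrophilic aromatic nitration; with the para position blocked, the hydroxyl directs to its only free ortho position.

Step 4
Reactants: 6 4-bromo-2-methoxy-6-nitrophenol
Product: 7 2-amino-4-bromo-6-methoxyphenol
Conditions: Na2S2O4, THF/H2O (1:1), 60 °C; used directly under argon
Reagents that add atoms: none
Why: Dithionite reduction of the nitroarene to the aniline leaves the aryl bromide untouched, unlike catalytic hydrogenation.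

Step 5
Reactants: 8 resorcinol
Product: 9 1,3-dimethoxybenzene
Conditions: MeI (2.5 equiv), K2CO3, acetone, reflux
Reagents that add atoms: iodomethane (CI)
Why: Double Williamson O-methylation of the phenoxide in an aprotic solvent.

Step 6
Reactants: 9 1,3-dimethoxybenzene
Product: 12 2,6-dimethoxyphenol, via 2,6-dimethoxyphenyllithium 10 (not isolated), via lithium (2,6-dimethoxyphenyl)trimethoxyborate 11 (not isolated)
Conditions: n-BuLi, THF, 0 °C → rt; B(OMe)3, −78 °C → rt; 30% H2O2, AcOH, 0 °C → rt
Reagents that add atoms: hydrogen peroxide (OO)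
Why: Directed ortho-metalation at C2, where both methoxy groups cooperate, followed by borylation and peroxide oxidation.

Step 7
Reactants: 12 2,6-dimethoxyphenol
Product: 13 (2,6-dimethoxyphenoxy)triisopropylsilane
Conditions: i-Pr3SiCl, imidazole, DMF, 50 °C
Reagents that add atoms: chlorotriisopropylsilane (CC(C)[Si](Cl)(C(C)C)C(C)C)
Why: Silyl ether formation; the bulky triisopropylsilyl group resists the basic aqueous conditions of the later couplings.

Step 8
Reactants: 13 (2,6-dimethoxyphenoxy)triisopropylsilane; 14 (E)-1-bromoprop-1-ene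
Product: 16 {2,6-dimethoxy-4-[(E)-prop-1-enyl]phenoxy}triisopropylsilane, via pinacol arylboronate 15 (not isolated)
Conditions: [Ir(OMe)(cod)]2 (1.5 mol %), 4,4'-di-tert-butyl-2,2'-bipyridine (3 mol %), B2pin2 (1.0 equiv), THF, 80 °C; then PdCl2(dppf) (3 mol %), 3 M aq K3PO4, 14 (1.5 equiv), 60 °C, sealed tube
Reagents that add atoms: none
Why: Sterically controlled iridium-catalysed C–H borylation hits the only C–H without an ortho substituent (C4), and the one-pot Suzuki–Miyaura coupling with the alkenyl bromide retains the E geometry.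

Step 9
Reactants: 7 2-amino-4-bromo-6-methoxyphenol; 16 {2,6-dimethoxy-4-[(E)-prop-1-enyl]phenoxy}triisopropylsilane
Product: 18 (2R,3R)-5-bromo-2-[3,5-dimethoxy-4-(triisopropylsilyloxy)phenyl]-7-methoxy-3-methyl-2,3-dihydrobenzofuran, via arenediazonium tetrafluoroborate 17 (not isolated)
Conditions: NOBF4 (0.98 equiv), MeCN, −20 → 0 °C; then transfer into Pd2(dba)3 (2.5 mol %), (S)-4-tert-butyl-2-[5-(trifluoromethyl)pyridin-2-yl]-4,5-dihydrooxazole (7 mol %), ZnCO3 (2 equiv), 16 (1.2 equiv), DMF, 0 → 20 °C
Reagents that add atoms: none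
Why: Proposed new method: an enantioselective Heck–Matsuda oxyarylation (formal [3+2] heteroannulation) of an (E)-1-arylpropene; the diazonium 17 adds oxidatively to zerovalent palladium to give a cationic aryl complex of divalent palladium held by the chiral pyridine–oxazoline; enantio-determining syn migratory insertion puts the aryl group on the methyl-bearing alkene carbon (forming C3–C3a and setting C3 as R) and palladium on the benzylic carbon as an η3-benzyl stabilised by the electron-rich ring; the ortho hydroxyl then closes the C2–O bond faster than β-hydride elimination (inner-sphere C–O reductive elimination, or ionisation to the quinone-methide-like benzylic cation and ring closure), giving the favoured 2,3-trans ring and so C2 as R; the closest known reaction types are the racemic ligand-free Heck–Matsuda oxyarylation of (E)-arylpropenes with in situ 2-hydroxyarenediazonium salts and enantioselective Heck–Matsuda arylations of other alkenes with chiral pyridine–oxazoline ligands.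

Step 10
Reactants: 18 (2R,3R)-5-bromo-2-[3,5-dimethoxy-4-(triisopropylsilyloxy)phenyl]-7-methoxy-3-methyl-2,3-dihydrobenzofuran; 19 potassium (E)-trifluoro(prop-1-enyl)borate
Product: 20 (2R,3R)-2-[3,5-dimethoxy-4-(triisopropylsilyloxy)phenyl]-7-methoxy-3-methyl-5-[(E)-prop-1-enyl]-2,3-dihydrobenzofuran
Conditions: PdCl2(dppf)·CH2Cl2 (3 mol %), Cs2CO3 (3 equiv), THF/H2O (10:1), 70 °C
Reagents that add atoms: none
Why: Suzuki–Miyaura coupling of the aryl bromide with an alkenyltrifluoroborate proceeds with retention of the E geometry and does not touch the two sp3 stereocenters.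

Step 11
Reactants: 20 (2R,3R)-2-[3,5-dimethoxy-4-(triisopropylsilyloxy)phenyl]-7-methoxy-3-methyl-5-[(E)-prop-1-enyl]-2,3-dihydrobenzofuran
Product: 21 (2R,3R)-2-(4-hydroxy-3,5-dimethoxyphenyl)-7-methoxy-3-methyl-5-[(E)-prop-1-enyl]-2,3-dihydrobenzofuran
Conditions: Bu4NF (1.1 equiv), AcOH (1.1 equiv), THF, 0 °C
Reagents that add atoms: none
Why: Fluoride-mediated desilylation; the acetic acid buffer protonates the phenoxide at once, so no quinone methide ring opening can disturb C2, and C3 is not epimerisable.

**Compound list**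
1 | anisole | COc1ccccc1 | starting material
2 | 2-methoxyphenyllithium | [Li]c1ccccc1OC | intermediate
3 | lithium trimethoxy(2-methoxyphenyl)borate | [Li+].COc1ccccc1[B-](OC)(OC)OC | intermediate
4 | 2-methoxyphenol | COc1ccccc1O | intermediate
5 | 4-bromo-2-methoxyphenol | COc1cc(Br)ccc1O | intermediate
6 | 4-bromo-2-methoxy-6-nitrophenol | COc1cc(Br)cc([N+](=O)[O-])c1O | intermediate
7 | 2-amino-4-bromo-6-methoxyphenol | COc1cc(Br)cc(N)c1O | intermediate
8 | resorcinol | Oc1cccc(O)c1 | starting material
9 | 1,3-dimethoxybenzene | COc1cccc(OC)c1 | intermediate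
10 | 2,6-dimethoxyphenyllithium | [Li]c1c(OC)cccc1OC | intermediate
11 | lithium (2,6-dimethoxyphenyl)trimethoxyborate | [Li+].COc1cccc(OC)c1[B-](OC)(OC)OC | intermediate
12 | 2,6-dimethoxyphenol | COc1cccc(OC)c1O | intermediate
13 | (2,6-dimethoxyphenoxy)triisopropylsilane | COc1cccc(OC)c1O[Si](C(C)C)(C(C)C)C(C)C | intermediate
14 | (E)-1-bromoprop-1-ene | C/C=C/Br | starting material
15 | 2-[3,5-dimethoxy-4-(triisopropylsilyloxy)phenyl]-4,4,5,5-tetramethyl-1,3,2-dioxaborolane | COc1cc(cc(OC)c1O[Si](C(C)C)(C(C)C)C(C)C)B1OC(C)(C)C(C)(C)O1 | intermediate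
16 | {2,6-dimethoxy-4-[(E)-prop-1-enyl]phenoxy}triisopropylsilane | C/C=C/c1cc(OC)c(O[Si](C(C)C)(C(C)C)C(C)C)c(OC)c1 | intermediate
17 | 5-bromo-2-hydroxy-3-methoxybenzenediazonium tetrafluoroborate | COc1cc(Br)cc([N+]#N)c1O.F[B-](F)(F)F | intermediate
18 | (2R,3R)-5-bromo-2-[3,5-dimethoxy-4-(triisopropylsilyloxy)phenyl]-7-methoxy-3-methyl-2,3-dihydrobenzofuran | Brc1cc(OC)c2c(c1)[C@@H](C)[C@H](c1cc(OC)c(O[Si](C(C)C)(C(C)C)C(C)C)c(OC)c1)O2 | intermediate
19 | potassium (E)-trifluoro(prop-1-enyl)borate | [K+].C/C=C/[B-](F)(F)F | starting material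
20 | (2R,3R)-2-[3,5-dimethoxy-4-(triisopropylsilyloxy)phenyl]-7-methoxy-3-methyl-5-[(E)-prop-1-enyl]-2,3-dihydrobenzofuran | C/C=C/c1cc(OC)c2c(c1)[C@@H](C)[C@H](c1cc(OC)c(O[Si](C(C)C)(C(C)C)C(C)C)c(OC)c1)O2 | intermediate
21 | (2R,3R)-2-(4-hydroxy-3,5-dimethoxyphenyl)-7-methoxy-3-methyl-5-[(E)-prop-1-enyl]-2,3-dihydrobenzofuran | C/C=C/c1cc(OC)c2c(c1)[C@@H](C)[C@H](c1cc(OC)c(O)c(OC)c1)O2 | target

**Totals**
Total step count: 11 (steps 1–4 make the ring A fragment, steps 5–8 the arylpropene fragment, steps 9–11 are shared).
Longest linear sequence: 7 steps (1–4 then 9–11, or 5–8 then 9–11).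

**Steps most likely to fail**

Step 9 (the proposed new oxyarylation). The risks are a racemic ligand-free background reaction, modest enantioselectivity on an acyclic alkene, and β-hydride elimination to the plain Heck product. The fallback moves stereocontrol from the catalyst to a resolution and uses known chemistry only. It sets out from 7 and 16. The racemic ligand-free oxyarylation (NOBF4, MeCN, then Pd2(dba)3, ZnCO3, rt, passing through 17) gives racemic trans-5-bromo-2-[3,5-dimethoxy-4-(triisopropylsilyloxy)phenyl]-7-methoxy-3-methyl-2,3-dihydrobenzofuran F1. Preparative chiral-phase SFC separates it; the (2S,3S)-enantiomer F2 is set aside, and the (2R,3R)-enantiomer is 18, where the route is rejoined.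

Step 8 (one-pot C–H borylation and Suzuki coupling with a volatile alkenyl bromide). The risks are incomplete borylation of the electron-rich arene and loss of bromopropene. The fallback replaces C–H borylation and cross-coupling by a sigmatropic route and sets out from 12. Allyl bromide and K2CO3 in acetone give 2-(allyloxy)-1,3-dimethoxybenzene F3. Heating at 200 °C in N,N-diethylaniline (Claisen then Cope shift to the para position, both ortho positions being blocked) gives 4-allyl-2,6-dimethoxyphenol F4. i-Pr3SiCl and imidazole give (4-allyl-2,6-dimethoxyphenoxy)triisopropylsilane F5. RuHCl(CO)(PPh3)3 (1 mol %) in toluene at 80 °C moves the double bond into conjugation and gives 16 (E strongly favoured), where the route is rejoined.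

Step 3 (nitration of an electron-rich bromophenol). The risks are oxidation to quinones and ipso loss of bromine. The fallback brings in nitrogen by azo coupling instead of nitration and sets out from 5. Benzenediazonium tetrafluoroborate in aqueous NaOH/pyridine at 0 °C couples at the only free ortho position of the phenoxide and gives 4-bromo-2-methoxy-6-[(E)-phenyldiazenyl]phenol F6. Na2S2O4 in aqueous EtOH at 60 °C cleaves the N=N bond; the aniline formed is extracted from the basic phenoxide solution, and neutralisation gives 7, where the route is rejoined without passing through 6.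

**Further compounds**
F1 | step 9 | racemic trans-5-bromo-2-[3,5-dimethoxy-4-(triisopropylsilyloxy)phenyl]-7-methoxy-3-methyl-2,3-dihydrobenzofuran (1:1 mixture of 18 and F2) | Brc1cc(OC)c2c(c1)[C@@H](C)[C@H](c1cc(OC)c(O[Si](C(C)C)(C(C)C)C(C)C)c(OC)c1)O2.Brc1cc(OC)c2c(c1)[C@H](C)[C@@H](c1cc(OC)c(O[Si](C(C)C)(C(C)C)C(C)C)c(OC)c1)O2
F2 | step 9 | (2S,3S)-5-bromo-2-[3,5-dimethoxy-4-(triisopropylsilyloxy)phenyl]-7-methoxy-3-methyl-2,3-dihydrobenzofuran | Brc1cc(OC)c2c(c1)[C@H](C)[C@@H](c1cc(OC)c(O[Si](C(C)C)(C(C)C)C(C)C)c(OC)c1)O2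
F3 | step 8 | 2-(allyloxy)-1,3-dimethoxybenzene | C=CCOc1c(OC)cccc1OC
F4 | step 8 | 4-allyl-2,6-dimethoxyphenol | C=CCc1cc(OC)c(O)c(OC)c1
F5 | step 8 | (4-allyl-2,6-dimethoxyphenoxy)triisopropylsilane | C=CCc1cc(OC)c(O[Si](C(C)C)(C(C)C)C(C)C)c(OC)c1
F6 | step 3 | 4-bromo-2-methoxy-6-[(E)-phenyldiazenyl]phenol | COc1cc(Br)cc(/N=N/c2ccccc2)c1O
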